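(Readings and results are simulated for substances that don't exist, and the scatter is random.)

Target cannot stand in a flask before substrate has left it, so the first thing to count is how often the substrate has been turned over in the time allowed.

| flask | substrate | partner | second reagent | temperature | remark | time |
|---|---|---|---|---|---|---|
| east | 0.30 M | 0.23 M | 0.54 M | −10 °C | run made earlier |  |
| south-west | 0.30 M | 0.34 M | 0.54 M | 25 °C | run made earlier |  |
| west | 0.60 M | 0.45 M | 0.54 M | −10 °C | run made earlier |  |
| delta | 0.30 M | 0.450 M | 0.540 M | 15 °C |  | 5.0 h |
| theta | 0.30 M | 0.450 M | 0.540 M | −5 °C |  | 5.0 h |
| gamma | 0.30 M | 0.450 M | 0.540 M | 35 °C |  | 5.0 h |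
| epsilon | 0.30 M | 0.450 M | 0.540 M | 55 °C |  | 5.0 h |

- east (time / h: target / %, substrate / %): 3.00: 0.3, 99.3; 5.00: 0, 99.8; 8.00: 0.2, 99.1; 10.0: 0, 99.1
- south-west (time / min: target / %, substrate / %): 30.0: 0, 96.1; 60.0: 1.3, 92.2; 90.0: 2.3, 89.5; 120: 3.7, 86.5
- west (time / h: target / %, substrate / %): 1.33: 0, 99.2; 3.00: 0, 99.0; 6.00: 0.2, 99.2; 10.0: 0.3, 98.6

(each reading ± 0.3 percentage points)



- the best flask by amount of target, in percent of the substrate charged; "all alike" if 1.5 percentage points covers them all (delta / theta / gamma / epsilon / all alike)
- amount of target at the end, in percent of the substrate charged, delta
- amount of target at the end, in percent of the substrate charged, theta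
- amount of target at the end, in percent of the substrate charged, gamma
- amount of target at the end, in percent of the substrate charged, epsilon

Two chemists argue over these flasks; the count below is my own reckoning, and each reads it differently. In the south-west run the substrate falls to 86.5% after 120 min. Taken as first order in substrate and in partner, this reads as a constant of 0.213 L mol⁻¹ h⁻¹. The west run, with 98.6% left after 10.0 h, reads as 0.00313 L mol⁻¹ h⁻¹, a rough value, since its small loss stands against a scatter of 0.3 percentage points.

A straight line through the logarithms of these two constants against temperature gives a rough constant for each asked flask, and multiplying it by c_partner as charged and by the time gives a pure number. For gamma that number is 1.60. This is N, the turnovers: how many substrate lifetimes the time allows at the charged partner. Substrate left is then about exp(−N), and the count runs high once partner has fallen. Theta gets 0.0129, delta 0.144 and epsilon 17.9, ten times gamma's count.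

The first chemist holds that target follows the turnover of substrate after a lag, and hers is the forecast, reckoned her own way: 0.1% for theta, 3.7% for delta, 45% for gamma, 85% for epsilon, best epsilon, a flask she calls “near complete, barring unseen side or decomposition reactions” and shades down.

The second holds that N says how much substrate has gone and nothing about what it became. At the last reading of the south-west run, target reads as 27.4% of the substrate lost. The second reagent was charged there at 1.80 per substrate, which, he says, may leave some to act on target as well. Turnovers far past one, he says, are time spent by target in a hot flask, so he bets on gamma.

The simulation gives 0.106% for theta, 4.90% for delta, 31.6% for gamma and 18.0% for epsilon. The best flask is gamma, richer in target than the others, so the second chemist wins.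

    substrate + partner → intermediate (k = 0.640 L mol⁻¹ h⁻¹, Ea = 79.0 kJ mol⁻¹)
    second reagent + intermediate → target (k = 1.50 L mol⁻¹ h⁻¹, Ea = 56.0 kJ mol⁻¹)
    second reagent + target → over-reaction product (k = 0.500 L mol⁻¹ h⁻¹, Ea = 87.0 kJ mol⁻¹)
    (constants at 35 °C)

Epsilon, reckoned at N of 17.9, ended with 1.48% of the substrate, yet its target stands at 18.0% beside 73.0% of over-reaction product. The same run without the conversion of second reagent + target holds 97.3% of target, so that step is the main reason for epsilon's shortfall. The first chemist's view fits the neighbour of theta at 20 °C, where the line gives N of 0.263, so 23.1% of the substrate gone. That flask kept 76.2% of its substrate and holds 10.0% of target against 0.907% of over-reaction product.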